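**Plan**

- Retrosynthetic cuts, in order: the C2–C3 epoxide oxygen and the C9 acetate/carbinol; the C10–C1 bond (retro-Claisen, which re-forms an O–C3 bond); the O–C9 enol-ether bond; the C8 ester; C7–C8; C11–C13; C6–C7; C3–C2.
- Forward ring order: butenolide (C12–O–C6) → α-methylene lactone → eight-membered oxacycle (O, C9, C8, C7, C6, C5, C4, C3) → ten-membered carbocycle by a two-atom ring expansion → second epoxide.
- Enabling feature: C9 carries oxygen and C2/C3 are an (epoxidised) alkene in a 1,5-relation to it across C10–C1. Tying the C9 oxygen to C3 therefore gives an allyl vinyl ether C10=C9–O–C3–C2=C1 inside the oxacycle.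
- Stereochemistry: C3 by CBS reduction (relay centre, erased later); C4/C5 by C3–OH-directed epoxidation; C6 by catalyst-controlled alkynylation; C7 anti to the C6 substituent on the butenolide; C8 by Barbier addition then Mitsunobu inversion; C9 by Luche reduction; C2/C3 by epoxidation anti to the 4,5-epoxide; side chain by Sharpless epoxidation.

Key step: step 20

Remark: locants C1–C15 follow germacranolide numbering (lactone at C6/C7, CO2Me on C10, methyl on C4). The C3 carbinol centre only directs the C4–C5 epoxidation and becomes sp2 in the key step.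

**Step 1**
Reactants: 1 3-methylfuran-2(5H)-one; 2 vinylmagnesium bromide
Product: 4 rac-(2Z)-3-methylhexa-2,5-diene-1,4-diol, via lactol 3-methyl-2,5-dihydrofuran-2-ol 3 (not isolated)
Conditions: DIBAL-H, CH2Cl2, −78 °C; then 2 (3 equiv), THF, −78 → 0 °C
Reagents that add atoms: none
Why: Lactone half-reduction stops at the aluminium hemiacetal, and Grignard 1,2-addition to the ring-opened (Z)-hydroxy enal should give the diol with the Z geometry inherited from the ring.

**Step 2**
Reactants: 4 rac-(2Z)-3-methylhexa-2,5-diene-1,4-diol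
Product: 5 rac-(4Z)-4-methyl-6-(triethylsilyloxy)hexa-1,4-dien-3-ol
Conditions: TESCl (1.0 equiv), imidazole, CH2Cl2, −40 °C
Reagents that add atoms: chlorotriethylsilane, CC[Si](Cl)(CC)CC
Why: Silylation should select the unhindered primary hydroxyl over the secondary bis-allylic one.

**Step 3**
Reactants: 5 rac-(4Z)-4-methyl-6-(triethylsilyloxy)hexa-1,4-dien-3-ol
Product: 6 (4Z)-4-methyl-6-(triethylsilyloxy)hexa-1,4-dien-3-one
Conditions: MnO2, CH2Cl2, 20 °C
Reagents that add atoms: none
Why: MnO2 oxidation of an allylic alcohol is neutral, so the Z alkene and the silyl ether should survive.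

**Step 4**
Reactants: 6 (4Z)-4-methyl-6-(triethylsilyloxy)hexa-1,4-dien-3-one
Product: 7 (3R,4Z)-4-methyl-6-(triethylsilyloxy)hexa-1,4-dien-3-ol
Conditions: (S)-Me-CBS (10 mol %), BH3·SMe2, THF, −40 °C
Reagents that add atoms: none
Why: In this Corey–Bakshi–Shibata reduction the α-branched trisubstituted alkenyl group acts as the large substituent and vinyl as the small one, so the (S)-catalyst should give the (R)-carbinol by 1,2-reduction.

**Step 5**
Reactants: 7 (3R,4Z)-4-methyl-6-(triethylsilyloxy)hexa-1,4-dien-3-ol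
Product: 8 (3R,4Z)-4-methyl-3,6-bis(triethylsilyloxy)hexa-1,4-diene
Conditions: TESOTf, 2,6-lutidine, CH2Cl2, −78 °C
Reagents that add atoms: triethylsilyl triflate, CC[Si](CC)(CC)OS(=O)(=O)C(F)(F)F
Why: Silyl triflate silylation of a secondary alcohol is fast at low temperature and does not touch the stereocentre.

**Step 6**
Reactants: 8 (3R,4Z)-4-methyl-3,6-bis(triethylsilyloxy)hexa-1,4-diene
Product: 9 (2Z,4R)-3-methyl-4-(triethylsilyloxy)hexa-2,5-dienal
Conditions: (COCl)2, DMSO, CH2Cl2, −78 → −30 °C; Et3N
Reagents that add atoms: none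
Why: Swern conditions convert a primary triethylsilyl ether directly into the aldehyde while a secondary one survives, and the low temperature should keep the (Z)-enal from isomerising.

**Step 7**
Reactants: 9 (2Z,4R)-3-methyl-4-(triethylsilyloxy)hexa-2,5-dienal; 10 methyl propiolate
Product: 11 methyl (4R,5Z,7R)-4-hydroxy-6-methyl-7-(triethylsilyloxy)nona-5,8-dien-2-ynoate
Conditions: Me2Zn, ProPhenol ligand (enantiomer giving Si-face addition, 10 mol %), Ph3PO, toluene, 4 °C
Reagents that add atoms: none
Why: Zinc–ProPhenol-catalysed asymmetric alkynylation of an enal forms C6–C7 and sets C6 under catalyst control, the remote C3 centre exerting little bias.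

**Step 8**
Reactants: 11 methyl (4R,5Z,7R)-4-hydroxy-6-methyl-7-(triethylsilyloxy)nona-5,8-dien-2-ynoate
Product: 13 (5S)-5-[(1Z,3R)-2-methyl-3-(triethylsilyloxy)penta-1,4-dien-1-yl]furan-2(5H)-one, via methyl (2Z,4S,5Z,7R)-4-hydroxy-6-methyl-7-(triethylsilyloxy)nona-2,5,8-trienoate 12 (not isolated)
Conditions: H2 (1 atm), Lindlar catalyst, quinoline, EtOAc, 0 °C; then PPTS (cat.), CH2Cl2
Reagents that add atoms: none
Why: Lindlar semihydrogenation is alkyne-selective and gives the (Z)-γ-hydroxy enoate, which lactonises to the butenolide.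

**Step 9**
Reactants: 13 (5S)-5-[(1Z,3R)-2-methyl-3-(triethylsilyloxy)penta-1,4-dien-1-yl]furan-2(5H)-one
Product: 14 3-(hydroxymethyl) derivative of 13 (CH2OH on C11)
Conditions: 37% aq. HCHO, imidazole (cat.), THF–H2O, 25 °C
Reagents that add atoms: formaldehyde, C=O
Why: Morita–Baylis–Hillman hydroxymethylation of the cyclic enoate introduces C13 at the α-carbon, and the weak base should not touch the C6 centre.

**Step 10**
Reactants: 14 3-(hydroxymethyl) derivative of 13
Product: 15 3-(bromomethyl) derivative of 13 (CH2Br on C11)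
Conditions: CBr4, PPh3, 2,6-lutidine, CH2Cl2, −20 °C
Reagents that add atoms: carbon tetrabromide, BrC(Br)(Br)Br
Why: The Appel reaction converts the primary allylic alcohol into the bromide under neutral conditions that the silyl ether tolerates.

**Step 11**
Reactants: 16 methyl 4-hydroxybut-2-ynoate
Product: 17 methyl 4-oxobut-2-ynoate
Conditions: MnO2, CH2Cl2, 20 °C; filtered solution used at once
Reagents that add atoms: none
Why: MnO2 oxidises the propargylic alcohol to the ynal without over-oxidation.

**Step 12**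
Reactants: 15 3-(bromomethyl) derivative of 13; 17 methyl 4-oxobut-2-ynoate
Product: 18 6,7-trans α-methylene-γ-butyrolactone with the (8R)-carbinol CH(OH)–C≡C–CO2Me on C7 (8-epi)
Conditions: Zn dust, THF/sat. aq. NH4Cl, 0 °C
Reagents that add atoms: none
Why: In this Barbier allylation the ring-locked allylzinc attacks through C7 (SE2′) anti to the C6 side chain, giving the trans lactone, and a Zimmerman–Traxler chair with the alkynyl group equatorial should give the C7/C8 anti carbinol, which step 16 inverts.

**Step 13**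
Reactants: 19 angelic acid
Product: 20 (2Z)-2-methylbut-2-en-1-ol
Conditions: LiAlH4, Et2O, 0 °C
Reagents that add atoms: none
Why: Hydride reduction of the acid leaves the Z alkene geometry unchanged.

**Step 14**
Reactants: 20 (2Z)-2-methylbut-2-en-1-ol
Product: 21 [(2R,3S)-2,3-dimethyloxiran-2-yl]methanol
Conditions: Ti(OiPr)4 (cat.), D-(−)-diethyl tartrate, t-BuOOH, 4 Å MS, CH2Cl2, −20 °C
Reagents that add atoms: tert-butyl hydroperoxide, CC(C)(C)OO
Why: In the Sharpless asymmetric epoxidation the D-(−)-tartrate catalyst delivers oxygen to the face that gives the (2R,3S)-epoxy alcohol.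

**Step 15**
Reactants: 21 [(2R,3S)-2,3-dimethyloxiran-2-yl]methanol
Product: 22 (2S,3S)-2,3-dimethyloxirane-2-carboxylic acid
Conditions: RuCl3 (cat.), NaIO4, MeCN/CCl4/H2O, 0 → 20 °C
Reagents that add atoms: sodium periodate, [Na+].[O-]I(=O)(=O)=O; water, O
Why: Catalytic RuO4 oxidation takes the primary alcohol to the acid without opening the epoxide; the descriptor at C2 changes only because the priorities change.

**Step 16**
Reactants: 18 8-epi carbinol lactone; 22 (2S,3S)-2,3-dimethyloxirane-2-carboxylic acid
Product: 23 (8S)-epoxyangelate ester of the lactone ynoate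
Conditions: PPh3, DIAD (betaine pre-formed), toluene, −20 → 0 °C
Reagents that add atoms: none
Why: Mitsunobu esterification of the activated propargylic alcohol proceeds by SN2 inversion, which installs the ester and corrects C8 in one operation; pre-forming the betaine keeps free phosphine away from the ynoate.

**Step 17**
Reactants: 23 (8S)-epoxyangelate ester of the lactone ynoate
Product: 24 (3R)-C3 alcohol (triethylsilyl ether removed)
Conditions: HF·pyridine, pyridine, THF, 0 °C
Reagents that add atoms: none
Why: Buffered fluoride desilylation frees the bis-allylic alcohol without ionising it or opening the glycidic ester.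

**Step 18**
Reactants: 24 (3R)-C3 alcohol
Product: 25 cis-4,5-epoxide (threo to the C3 hydroxyl)
Conditions: VO(acac)2 (cat.), t-BuOOH, CH2Cl2, 0 °C
Reagents that add atoms: tert-butyl hydroperoxide, CC(C)(C)OO
Why: Hydroxyl-directed vanadium epoxidation picks the electron-rich trisubstituted alkene, and A(1,3) strain from the cis C6 substituent places C3–H in the alkene plane, so oxygen is delivered syn to the hydroxyl and sets C4 and C5 (threo).

**Step 19**
Reactants: 25 cis-4,5-epoxide with free C3 hydroxyl
Product: 26 eight-membered cyclic enol ether (oxocane O–C9(=C10H–CO2Me)–C8–C7–C6–C5–C4–C3, vinyl on C3)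
Conditions: t-BuOK (10 mol %), THF, 1 mM, −40 → 0 °C
Reagents that add atoms: none
Why: Intramolecular oxa-Michael addition (8-exo-dig) to the ynoate should be favoured because the cis-epoxide and the trans-lactone leave few rotatable bonds in the tether and the ynoate is far more electrophilic than the methylene lactone; Payne rearrangement is blocked because C4 is fully substituted.

**Step 20**
Reactants: 26 eight-membered cyclic enol ether
Product: 27 ten-membered β-keto ester (C9 ketone, C10H–CO2Me, C2=C3 ring-Z)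
Conditions: o-xylene, 140 °C, BHT (cat.), silanised glass
Reagents that add atoms: none
Why: Thermal [3,3]-sigmatropic (Claisen) rearrangement of the allyl vinyl ether C10=C9–O–C3–C2=C1 held in the oxacycle breaks C3–O as C10–C1 forms, so the ring oxygen becomes the C9 carbonyl and C10, C1 and C2 enter the ring (8 → 10 atoms). The closest known reaction types are the Claisen ring expansion of 2-methylene-6-vinyltetrahydropyrans to cyclooct-4-enones and the thermal Claisen of allyl β-alkoxyacrylates made from allylic alcohols and alkynoates. The ten-membered ring thus closes not by an exo or endo cyclisation but by a two-atom ring expansion through a six-membered pericyclic array bridged by the C4–C8 tether. The new centre C10 is uncontrolled and irrelevant (epimerisable, sp2 after step 21), C3 loses its stereocentre, and the tether should force the C3–C4 bond pseudo-axial as in the tetrahydropyran precedents, giving the ring-Z C2=C3 bond. The step needs this Z geometry and no competing [3,3] path: the C4–C5 alkene is already an epoxide, so the vinyl group is the only allyl partner, and neutral acid-free conditions keep the vinyl epoxide intact. Formation of the C=O bond and relief of transannular strain in the oxocane drive the reaction.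

**Step 21**
Reactants: 27 ten-membered β-keto ester
Product: 30 cross-conjugated dienone ester (C9 ketone, C10(CO2Me)=C1 ring-Z, C2=C3 Z), via α-phenylselanyl β-keto ester 28 (not isolated), via selenoxide 29 (not isolated)
Conditions: PhSeCl, pyridine, CH2Cl2, 0 °C; then mCPBA (1.05 equiv), −78 → 0 °C
Reagents that add atoms: none
Why: Selenenylation of the β-keto ester enol at C10 and selenoxide syn-elimination can only engage the C1 hydrogens, giving the alkylidene β-keto ester, which should settle in the less strained ring-cis geometry.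

**Step 22**
Reactants: 30 cross-conjugated dienone ester
Product: 31 (9R)-allylic alcohol (C9–OH cis to the C8 ester)
Conditions: NaBH4, CeCl3·7H2O, MeOH, −78 °C
Reagents that add atoms: none
Why: Luche conditions give 1,2-reduction of the enone without touching the methylene lactone, and hydride is expected on the peripheral face anti to the C8–O bond (erythro, cis-diol pattern).

**Step 23**
Reactants: 31 (9R)-allylic alcohol
Product: 32 9-acetate
Conditions: Ac2O, pyridine, DMAP (cat.), CH2Cl2, 0 °C
Reagents that add atoms: acetic anhydride, CC(=O)OC(C)=O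
Why: Prompt acetylation of the only free hydroxyl fixes C9 before the hindered neighbouring ester can migrate.

**Step 24**
Reactants: 32 9-acetate
Product: 33 CNP0077535.3 (target)
Conditions: dimethyldioxirane, acetone, 0 °C
Reagents that add atoms: dimethyldioxirane, CC1(C)OO1
Why: Electrophilic epoxidation picks the γ,δ-alkene C2=C3 over the two electron-poor alkenes, and attack anti to the neighbouring 4,5-epoxide oxygen should give the cis-2,3-epoxide on the opposite face.

**Compound list**

1 | 3-methylfuran-2(5H)-one | CC1=CCOC1=O | starting material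
2 | vinylmagnesium bromide | C=C[Mg]Br | starting material
3 | 3-methyl-2,5-dihydrofuran-2-ol (lactol, racemic, present as aluminium alkoxide) | CC1=CCOC1O | intermediate
4 | rac-(2Z)-3-methylhexa-2,5-diene-1,4-diol | C=CC(O)/C(C)=C\CO | intermediate
5 | rac-(4Z)-4-methyl-6-(triethylsilyloxy)hexa-1,4-dien-3-ol | C=CC(O)/C(C)=C\CO[Si](CC)(CC)CC | intermediate
6 | (4Z)-4-methyl-6-(triethylsilyloxy)hexa-1,4-dien-3-one | C=CC(=O)/C(C)=C\CO[Si](CC)(CC)CC | intermediate
7 | (3R,4Z)-4-methyl-6-(triethylsilyloxy)hexa-1,4-dien-3-ol | C=C[C@@H](O)/C(C)=C\CO[Si](CC)(CC)CC | intermediate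
8 | (3R,4Z)-4-methyl-3,6-bis(triethylsilyloxy)hexa-1,4-diene | C=C[C@@H](O[Si](CC)(CC)CC)/C(C)=C\CO[Si](CC)(CC)CC | intermediate
9 | (2Z,4R)-3-methyl-4-(triethylsilyloxy)hexa-2,5-dienal | C=C[C@@H](O[Si](CC)(CC)CC)/C(C)=C\C=O | intermediate
10 | methyl propiolate | C#CC(=O)OC | starting material
11 | methyl (4R,5Z,7R)-4-hydroxy-6-methyl-7-(triethylsilyloxy)nona-5,8-dien-2-ynoate | C=C[C@@H](O[Si](CC)(CC)CC)/C(C)=C\[C@@H](O)C#CC(=O)OC | intermediate
12 | methyl (2Z,4S,5Z,7R)-4-hydroxy-6-methyl-7-(triethylsilyloxy)nona-2,5,8-trienoate | C=C[C@@H](O[Si](CC)(CC)CC)/C(C)=C\[C@@H](O)/C=C\C(=O)OC | intermediate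
13 | (5S)-5-[(1Z,3R)-2-methyl-3-(triethylsilyloxy)penta-1,4-dien-1-yl]furan-2(5H)-one | O=C1O[C@H](/C=C(C)\[C@H](O[Si](CC)(CC)CC)C=C)C=C1 | intermediate
14 | 3-(hydroxymethyl) derivative of 13, same configuration | O=C1O[C@H](/C=C(C)\[C@H](O[Si](CC)(CC)CC)C=C)C=C1CO | intermediate
15 | 3-(bromomethyl) derivative of 13, same configuration | O=C1O[C@H](/C=C(C)\[C@H](O[Si](CC)(CC)CC)C=C)C=C1CBr | intermediate
16 | methyl 4-hydroxybut-2-ynoate | OCC#CC(=O)OC | starting material
17 | methyl 4-oxobut-2-ynoate | O=CC#CC(=O)OC | intermediate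
18 | 6,7-trans α-methylene-γ-butyrolactone; C6 carries the (1Z,3R)-2-methyl-3-(triethylsilyloxy)penta-1,4-dienyl chain; C7 carries (R)-CH(OH)–C≡C–CO2Me (8-epi) | C=C1C(=O)O[C@H](/C=C(C)\[C@H](O[Si](CC)(CC)CC)C=C)[C@H]1[C@@H](O)C#CC(=O)OC | intermediate
19 | angelic acid, (2Z)-2-methylbut-2-enoic acid | C/C=C(/C)C(=O)O | starting material
20 | (2Z)-2-methylbut-2-en-1-ol | C/C=C(/C)CO | intermediate
21 | [(2R,3S)-2,3-dimethyloxiran-2-yl]methanol | OC[C@@]1(C)O[C@H]1C | intermediate
22 | (2S,3S)-2,3-dimethyloxirane-2-carboxylic acid | OC(=O)[C@@]1(C)O[C@H]1C | intermediate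
23 | lactone 18 with inverted C8 (8S) esterified by 22 | C=C1C(=O)O[C@H](/C=C(C)\[C@H](O[Si](CC)(CC)CC)C=C)[C@H]1[C@H](OC(=O)[C@@]2(C)O[C@H]2C)C#CC(=O)OC | intermediate
24 | 23 with free (3R)-hydroxyl | C=C1C(=O)O[C@H](/C=C(C)\[C@H](O)C=C)[C@H]1[C@H](OC(=O)[C@@]2(C)O[C@H]2C)C#CC(=O)OC | intermediate
25 | 24 with cis-4,5-epoxide, threo to the C3 hydroxyl | C=C1C(=O)O[C@H]([C@H]2O[C@@]2(C)[C@H](O)C=C)[C@H]1[C@H](OC(=O)[C@@]2(C)O[C@H]2C)C#CC(=O)OC | intermediate
26 | eight-membered cyclic (E)-enol ether: oxocane O–C9(=CH–CO2Me)–C8–C7–C6–C5–C4–C3, vinyl on C3, trans-fused to the methylene lactone at C6/C7, cis-4,5-epoxide, 8-epoxyangelate | C=C1C(=O)O[C@H]2[C@H]1[C@H](OC(=O)[C@@]3(C)O[C@H]3C)/C(=C\C(=O)OC)O[C@H](C=C)[C@]1(C)O[C@H]21 | intermediate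
27 | ten-membered β-keto ester: C9 ketone, C10H–CO2Me (epimer mixture), (2Z)-alkene, 4,5-epoxide, 6,7-lactone, 8-epoxyangelate | C=C1C(=O)O[C@H]2[C@H]1[C@H](OC(=O)[C@@]3(C)O[C@H]3C)C(=O)C(C(=O)OC)C/C=C\[C@]1(C)O[C@H]21 | intermediate
28 | 10-(phenylselanyl) derivative of 27 | C=C1C(=O)O[C@H]2[C@H]1[C@H](OC(=O)[C@@]3(C)O[C@H]3C)C(=O)C([Se]c3ccccc3)(C(=O)OC)C/C=C\[C@]1(C)O[C@H]21 | intermediate
29 | selenoxide of 28 | C=C1C(=O)O[C@H]2[C@H]1[C@H](OC(=O)[C@@]3(C)O[C@H]3C)C(=O)C([Se](=O)c3ccccc3)(C(=O)OC)C/C=C\[C@]1(C)O[C@H]21 | intermediate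
30 | dienone ester: C9 ketone, C10(CO2Me)=C1 ring-cis, (2Z)-alkene | C=C1C(=O)O[C@H]2[C@H]1[C@H](OC(=O)[C@@]3(C)O[C@H]3C)C(=O)/C(C(=O)OC)=C\C=C/[C@]1(C)O[C@H]21 | intermediate
31 | 9-alcohol of 30, C9–OH cis to C8–O | C=C1C(=O)O[C@H]2[C@H]1[C@H](OC(=O)[C@@]3(C)O[C@H]3C)[C@H](O)/C(C(=O)OC)=C\C=C/[C@]1(C)O[C@H]21 | intermediate
32 | 9-acetate of 31 | C=C1C(=O)O[C@H]2[C@H]1[C@H](OC(=O)[C@@]3(C)O[C@H]3C)[C@H](OC(C)=O)/C(C(=O)OC)=C\C=C/[C@]1(C)O[C@H]21 | intermediate
33 | CNP0077535.3 | C=C1C(=O)O[C@H]2[C@H]1[C@H](OC(=O)[C@@]1(C)O[C@H]1C)[C@H](OC(C)=O)/C(C(=O)OC)=C\[C@H]1O[C@H]1[C@]1(C)O[C@H]21 | target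

**Count**

Total steps: 24. Longest linear sequence: 20 (steps 1–10, 12, 16–24).

**Steps most likely to fail**

Step 19. The alkoxide-mediated eight-membered ring closure may be outrun by intermolecular addition, by base-induced isomerisation of the γ-acyloxy ynoate, or by acyl migration. The fallback sets out from 25 and avoids any alkoxide: a cationic gold(I) catalyst (JohnPhosAu(NCMe)SbF6, CH2Cl2, high dilution) activates the ynoate as a π-acid for anti-hydroalkoxylation. This should give the (Z)-enol ether isomer of 26, F1. Because C10 loses its geometry in the rearrangement, F1 is heated as in step 20 and rejoins the route at 27.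

Step 20. The bridged transition state may be reached only with the C3–C4 bond pseudo-equatorial, which would form the C2=C3 bond with E geometry. The fallback sets out from 26 and accepts this outcome: the (2E)-isomer of 27, F2, is taken through the selenenylation–elimination of step 21 to the (2E)-isomer of 30, F3. The C2=C3 bond is then conjugated and is equilibrated with catalytic iodine in CH2Cl2 under daylight to the less strained Z,Z-dienone, rejoining the route at 30.

Step 22. Hydride may add to the other face of the C9 ketone, so that facial selectivity is poor or reversed. The fallback sets out from 30 and uses the 9-epimeric alcohol, F4, from the same reduction. The acetate is then installed with inversion by Mitsunobu reaction with acetic acid (PPh3, DIAD, toluene, 0 °C), rejoining the route at 32.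

**Further compounds**

F1 | step 19 | (Z)-enol ether isomer of 26 | C=C1C(=O)O[C@H]2[C@H]1[C@H](OC(=O)[C@@]3(C)O[C@H]3C)/C(=C/C(=O)OC)O[C@H](C=C)[C@]1(C)O[C@H]21
F2 | step 20 | (2E)-isomer of 27 | C=C1C(=O)O[C@H]2[C@H]1[C@H](OC(=O)[C@@]3(C)O[C@H]3C)C(=O)C(C(=O)OC)C/C=C/[C@]1(C)O[C@H]21
F3 | step 20 | (2E)-isomer of 30 | C=C1C(=O)O[C@H]2[C@H]1[C@H](OC(=O)[C@@]3(C)O[C@H]3C)C(=O)/C(C(=O)OC)=C\C=C\[C@]1(C)O[C@H]21
F4 | step 22 | 9-epimer of 31 | C=C1C(=O)O[C@H]2[C@H]1[C@H](OC(=O)[C@@]3(C)O[C@H]3C)[C@@H](O)/C(C(=O)OC)=C\C=C/[C@]1(C)O[C@H]21
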